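**Plan**

- Retrosynthetic cuts, in order: the two phenols back to MOM ethers; the ring C=C back to a ketone on the ring =CH– carbon (through the more substituted enol triflate); then, in that cyclohexanone, the ring bond from the methyl-bearing carbon to the prenyl-bearing carbon and the ring bond from the aroyl-bearing carbon to the phenyl-bearing carbon. This leaves the aryl dienone ArCO–CH=CH–CH2CH=CMe2 and the 2-silyloxydiene of (E)-1-phenylpent-1-en-3-one; the dienone is cut at its enone C=C (aldol) to an aryl methyl ketone and 4-methylpent-3-enal.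
- Enabling feature: in the cyclohexene ring the only unsubstituted sp2 carbon (=CH–) is 1,4 to the aroyl-bearing ring carbon, flanked by the methyl-bearing carbon on one side and, through the ring CH2, by the phenyl-bearing carbon on the other. An oxygen on that carbon turns this four-carbon arc into a 2-oxydiene whose enol-ether end matches the enone β-carbon and whose styryl end matches the enone α-carbon.
- Forward order: the arene is adjusted first (ortho-demethylation, MOM), the side chain is joined by aldol addition/elimination, the carbocycle is made in one [4+2] event, the alkene is placed by triflation/reduction, and the phenols are released last.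
- Stereochemistry: the prenyl-bearing centre is set by a chiral oxazaborolidinium catalyst (face of the enone); the aroyl-bearing centre follows from the E-alkene; the phenyl-bearing centre is relayed in the same flask by equilibration to the all-equatorial ketone.

Key step: step 7

The enantiomer of the oxazaborolidinium salt used is the one that leaves open the enone face that is Re at the α-carbon and Si at the β-carbon; the sense is checked in the first run.

**Route**

Step 1
Reactants: 1 1-(6-hydroxy-2,3,4-trimethoxyphenyl)ethan-1-one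
Product: 2 1-(2,6-dihydroxy-3,4-dimethoxyphenyl)ethan-1-one
Conditions: BCl3 (3 equiv), CH2Cl2, –78 → 0 °C; H2O
Reagents that add atoms: none
Why: Chelation-directed Lewis-acid ether cleavage: boron held between the ketone oxygen and the flanking oxygen activates only the methoxy group ortho to the carbonyl, so the meta and para methyl ethers should stay (regioselective ortho-demethylation of an ortho-methoxyaryl ketone).

Step 2
Reactants: 2 1-(2,6-dihydroxy-3,4-dimethoxyphenyl)ethan-1-one
Product: 3 1-[2,6-bis(methoxymethoxy)-3,4-dimethoxyphenyl]ethan-1-one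
Conditions: NaH, MOMCl, DMF, 0 °C → rt
Reagents that add atoms: chloromethyl methyl ether, COCCl
Why: Williamson-type O-alkylation of the bis-phenoxide with the α-chloro ether; NaH in DMF is used because both phenols are hydrogen-bonded to the ketone.

Step 3
Reactants: 4 4-methylpent-3-en-1-ol
Product: 5 4-methylpent-3-enal
Conditions: Dess–Martin periodinane, pyridine, CH2Cl2, 0 °C
Reagents that add atoms: none
Why: Dess–Martin oxidation of a primary alcohol under buffered, non-enolising conditions, so the β,γ-double bond should not move into conjugation; the aldehyde is used at once.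

Step 4
Reactants: 3 1-[2,6-bis(methoxymethoxy)-3,4-dimethoxyphenyl]ethan-1-one; 5 4-methylpent-3-enal
Product: 6 1-[2,6-bis(methoxymethoxy)-3,4-dimethoxyphenyl]-3-hydroxy-6-methylhept-5-en-1-one (racemic)
Conditions: LiN(iPr)2, THF, –78 °C; then 5; AcOH
Reagents that add atoms: none
Why: Aldol addition of the kinetic lithium enolate of the methyl ketone to the aldehyde at –78 °C, where addition should outrun enolisation of the aldehyde; the new carbinol centre is racemic and is removed in step 5.

Step 5
Reactants: 6 1-[2,6-bis(methoxymethoxy)-3,4-dimethoxyphenyl]-3-hydroxy-6-methylhept-5-en-1-one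
Product: 8 (2E)-1-[2,6-bis(methoxymethoxy)-3,4-dimethoxyphenyl]-6-methylhepta-2,5-dien-1-one, via secondary mesylate 7 (not isolated)
Conditions: MsCl, Et3N, CH2Cl2, 0 °C → rt
Reagents that add atoms: none
Why: Mesylation followed by E1cB elimination of the β-mesyloxy ketone should give the conjugated (E)-enone; Et3N is too weak a base to move the skipped 5,6-double bond into conjugation.

Step 6
Reactants: 9 (1E)-1-phenylpent-1-en-3-one
Product: 10 triisopropyl{[(1E,3Z)-1-phenylpenta-1,3-dien-3-yl]oxy}silane
Conditions: iPr3SiOTf, Et3N, CH2Cl2, 0 °C → rt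
Reagents that add atoms: triisopropylsilyl trifluoromethanesulfonate, CC(C)[Si](OS(=O)(=O)C(F)(F)F)(C(C)C)C(C)C
Why: Soft enolisation (silyl triflate/amine) of the ethyl ketone at its only enolisable position gives the cross-conjugated silyl dienol ether, expected mainly as the (Z)-enol ether with the methyl group on the outside of the s-cis diene.

Step 7
Reactants: 8 (2E)-1-[2,6-bis(methoxymethoxy)-3,4-dimethoxyphenyl]-6-methylhepta-2,5-dien-1-one; 10 triisopropyl{[(1E,3Z)-1-phenylpenta-1,3-dien-3-yl]oxy}silane
Product: 12 (2R,3R,4S,5S)-4-[2,6-bis(methoxymethoxy)-3,4-dimethoxybenzoyl]-2-methyl-3-(3-methylbut-2-en-1-yl)-5-phenylcyclohexan-1-one, via endo silyl enol ether cycloadduct 11 (not isolated)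
Conditions: 1-(2-methylphenyl)-3,3-diphenyltetrahydro-1H,3H-pyrrolo[1,2-c][1,3,2]oxazaborole·HNTf2 (20 mol %, whichever enantiomer leads to 12), CH2Cl2, –78 → –20 °C; then Bu4NF, THF, 0 → 40 °C; AcOH
Reagents that add atoms: none
Why: The protonated oxazaborolidine binds the ketone oxygen of 8 on the lone pair away from the twisted tetra-alkoxyaryl ring, the enol-ether terminus of 10 (the CHMe carbon) attacks the β-carbon and the styryl terminus closes on the α-carbon, a strongly asynchronous Diels–Alder reaction that in its stepwise limit is a Mukaiyama–Michael addition followed by Michael ring closure. The closest known reaction type is the cationic-oxazaborolidine-catalysed [4+2] annulation of 2-silyloxydienes with α,β-unsaturated ketones. The one new ring, the six-membered carbocycle, is closed by intermolecular [4+2] cycloaddition (a 6-endo-trig Michael closure if stepwise), and the regiochemistry is secured by the substrate, because the silyloxy group (para director) and the phenyl group (ortho director) of 10 polarise the diene in the same sense. The prenyl-bearing centre is set by the catalyst, which should leave open the face of 8 that is Si at the β-carbon and Re at the α-carbon; this face selectivity is the only kinetic selectivity the step needs, since it is the same for endo and exo approach, and the aroyl-bearing centre is trans to it through the E geometry of 8. The phenyl-bearing centre and the transient methyl-bearing centre are set by thermodynamics: Bu4NF cleaves the silyl enol ether of 11 to the ring enolate, from which the ring-closing Michael addition is reversible and the α-centres exchange, so that the endo adduct 11 (phenyl cis to aroyl) and any exo isomer should converge on the all-equatorial ketone 12. The skipped diene of 8 should survive because neither free base nor protic acid is present during the cycloaddition stage.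

Step 8
Reactants: 12 (2R,3R,4S,5S)-4-[2,6-bis(methoxymethoxy)-3,4-dimethoxybenzoyl]-2-methyl-3-(3-methylbut-2-en-1-yl)-5-phenylcyclohexan-1-one
Product: 13 (3S,4R,5S)-4-[2,6-bis(methoxymethoxy)-3,4-dimethoxybenzoyl]-2-methyl-3-(3-methylbut-2-en-1-yl)-5-phenylcyclohex-1-en-1-yl trifluoromethanesulfonate
Conditions: LiN(SiMe3)2 (0.95 equiv), THF, 0 °C → rt; then PhNTf2, 0 °C → rt
Reagents that add atoms: N-phenylbis(trifluoromethanesulfonimide), FC(F)(F)S(=O)(=O)N(c1ccccc1)S(=O)(=O)C(F)(F)F
Why: Enolate triflation under thermodynamic control: with a slight deficit of base the lithium enolates should equilibrate by proton exchange to the more substituted (methyl-bearing) isomer, as for 2-methylcyclohexanone, and the triflimide traps it on oxygen; the hindered aroyl ketone has no accessible α-hydrogen, and the methyl-bearing stereocentre, no longer needed, becomes sp2.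

Step 9
Reactants: 13 (3S,4R,5S)-4-[2,6-bis(methoxymethoxy)-3,4-dimethoxybenzoyl]-2-methyl-3-(3-methylbut-2-en-1-yl)-5-phenylcyclohex-1-en-1-yl trifluoromethanesulfonate
Product: 14 [2,6-bis(methoxymethoxy)-3,4-dimethoxyphenyl][(1S,2S,6S)-3-methyl-2-(3-methylbut-2-en-1-yl)-6-phenylcyclohex-3-en-1-yl]methanone
Conditions: Pd(OAc)2 (5 mol %), PPh3, Bu3N, HCO2H, DMF, 60 °C
Reagents that add atoms: none
Why: Palladium-catalysed formate reduction of an enol triflate (oxidative addition of zerovalent palladium formed in situ, formate exchange, decarboxylation, C–H reductive elimination) replaces OTf by H without moving the double bond, which is now the trisubstituted ring alkene of the target; no stereocentre is touched.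

Step 10
Reactants: 14 [2,6-bis(methoxymethoxy)-3,4-dimethoxyphenyl][(1S,2S,6S)-3-methyl-2-(3-methylbut-2-en-1-yl)-6-phenylcyclohex-3-en-1-yl]methanone
Product: 15 (2,6-dihydroxy-3,4-dimethoxyphenyl)[(1S,2S,6S)-3-methyl-2-(3-methylbut-2-en-1-yl)-6-phenylcyclohex-3-en-1-yl]methanone
Conditions: 3 M HCl (aq), MeOH, 40 °C
Reagents that add atoms: none
Why: Acid-catalysed transacetalisation of the two aryl MOM ethers to methanol, fast for ethers ortho to a carbonyl; the aroyl-bearing centre is already in its more stable trans,trans arrangement, so enolisation cannot scramble it.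

**Compound list**

1 | 1-(6-hydroxy-2,3,4-trimethoxyphenyl)ethan-1-one | CC(=O)c1c(O)cc(OC)c(OC)c1OC | starting material
2 | 1-(2,6-dihydroxy-3,4-dimethoxyphenyl)ethan-1-one | CC(=O)c1c(O)cc(OC)c(OC)c1O | intermediate
3 | 1-[2,6-bis(methoxymethoxy)-3,4-dimethoxyphenyl]ethan-1-one | CC(=O)c1c(OCOC)cc(OC)c(OC)c1OCOC | intermediate
4 | 4-methylpent-3-en-1-ol | CC(C)=CCCO | starting material
5 | 4-methylpent-3-enal | CC(C)=CCC=O | intermediate
6 | 1-[2,6-bis(methoxymethoxy)-3,4-dimethoxyphenyl]-3-hydroxy-6-methylhept-5-en-1-one (racemic) | CC(C)=CCC(O)CC(=O)c1c(OCOC)cc(OC)c(OC)c1OCOC | intermediate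
7 | 1-[2,6-bis(methoxymethoxy)-3,4-dimethoxyphenyl]-6-methyl-1-oxohept-5-en-3-yl methanesulfonate (racemic, not isolated) | CC(C)=CCC(OS(C)(=O)=O)CC(=O)c1c(OCOC)cc(OC)c(OC)c1OCOC | intermediate
8 | (2E)-1-[2,6-bis(methoxymethoxy)-3,4-dimethoxyphenyl]-6-methylhepta-2,5-dien-1-one | CC(C)=CC/C=C/C(=O)c1c(OCOC)cc(OC)c(OC)c1OCOC | intermediate
9 | (1E)-1-phenylpent-1-en-3-one | CCC(=O)/C=C/c1ccccc1 | starting material
10 | triisopropyl{[(1E,3Z)-1-phenylpenta-1,3-dien-3-yl]oxy}silane | C/C=C(O[Si](C(C)C)(C(C)C)C(C)C)/C=C/c1ccccc1 | intermediate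
11 | [2,6-bis(methoxymethoxy)-3,4-dimethoxyphenyl]{(1S,2R,5R,6R)-5-methyl-6-(3-methylbut-2-en-1-yl)-2-phenyl-4-[(triisopropylsilyl)oxy]cyclohex-3-en-1-yl}methanone (endo adduct, not isolated) | COc1cc(OCOC)c(C(=O)[C@H]2[C@H](CC=C(C)C)[C@@H](C)C(O[Si](C(C)C)(C(C)C)C(C)C)=C[C@H]2c2ccccc2)c(OCOC)c1OC | intermediate
12 | (2R,3R,4S,5S)-4-[2,6-bis(methoxymethoxy)-3,4-dimethoxybenzoyl]-2-methyl-3-(3-methylbut-2-en-1-yl)-5-phenylcyclohexan-1-one | COc1cc(OCOC)c(C(=O)[C@H]2[C@H](CC=C(C)C)[C@@H](C)C(=O)C[C@@H]2c2ccccc2)c(OCOC)c1OC | intermediate
13 | (3S,4R,5S)-4-[2,6-bis(methoxymethoxy)-3,4-dimethoxybenzoyl]-2-methyl-3-(3-methylbut-2-en-1-yl)-5-phenylcyclohex-1-en-1-yl trifluoromethanesulfonate | COc1cc(OCOC)c(C(=O)[C@H]2[C@H](CC=C(C)C)C(C)=C(OS(=O)(=O)C(F)(F)F)C[C@@H]2c2ccccc2)c(OCOC)c1OC | intermediate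
14 | [2,6-bis(methoxymethoxy)-3,4-dimethoxyphenyl][(1S,2S,6S)-3-methyl-2-(3-methylbut-2-en-1-yl)-6-phenylcyclohex-3-en-1-yl]methanone | COc1cc(OCOC)c(C(=O)[C@H]2[C@H](CC=C(C)C)C(C)=CC[C@@H]2c2ccccc2)c(OCOC)c1OC | intermediate
15 | (2,6-dihydroxy-3,4-dimethoxyphenyl)[(1S,2S,6S)-3-methyl-2-(3-methylbut-2-en-1-yl)-6-phenylcyclohex-3-en-1-yl]methanone | COc1cc(O)c(C(=O)[C@H]2[C@H](CC=C(C)C)C(C)=CC[C@@H]2c2ccccc2)c(O)c1OC | target

**Step count**

Total: 10 steps. Longest linear sequence: 8 steps (steps 1, 2, 4, 5, 7, 8, 9, 10, from compound 1).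

**Steps most likely to fail**

Step 7. The β-alkyl enone may be too unreactive towards the 1,4-disubstituted diene at temperatures where the catalyst still discriminates the enone faces. The ring-opening/closing equilibration may also stay incomplete at the phenyl-bearing centre, or extend to cleavage of the first-formed bond and erode the enantiomeric purity. The fallback sets out from 9 and 8 and comes back at 12; it replaces the catalytic Lewis-acid cycloaddition by auxiliary-controlled enamine chemistry. Condensation of 9 with 2-(methoxymethyl)pyrrolidine of the handedness required for 12 (TiCl4, Et3N, toluene, 0 °C → rt) should give the chiral 2-aminodiene 2-(methoxymethyl)-1-[(1E,3E)-1-phenylpenta-1,3-dien-3-yl]pyrrolidine F1. Its Stork-type Michael addition to 8 (MeCN, rt → 50 °C) and reversible closure of the iminium–enolate should give the cyclic enamine [2,6-bis(methoxymethoxy)-3,4-dimethoxyphenyl]{(1S,2S,5R,6R)-4-[2-(methoxymethyl)pyrrolidin-1-yl]-5-methyl-6-(3-methylbut-2-en-1-yl)-2-phenylcyclohex-3-en-1-yl}methanone F2. Buffered hydrolysis (aq AcOH/NaOAc) releases the auxiliary and returns 12.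

Step 8. Enolisation towards the ring CH2 next to the phenyl-bearing carbon may compete, because the tetrasubstituted enolate suffers allylic strain with the neighbouring prenyl group; the regioisomeric triflate would then lead to the wrong alkene. The fallback sets out from 12 and comes back at 14, bypassing 13 and step 9. Reduction with LiBH(s-Bu)3 (THF, –78 °C) should deliver hydride equatorially to the cyclohexanone only, the hindered aroyl ketone being left, and give the axial alcohol [2,6-bis(methoxymethoxy)-3,4-dimethoxyphenyl][(1S,2R,3R,4S,6S)-4-hydroxy-3-methyl-2-(3-methylbut-2-en-1-yl)-6-phenylcyclohexyl]methanone F3. Its C–O bond is antiperiplanar to the tertiary C–H at the methyl-bearing carbon, so anti-elimination with Ph2S[OC(CF3)2Ph]2 (Martin sulfurane, CH2Cl2, rt) should follow the Zaitsev orientation and give 14.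

Step 10. Acid may add methanol or chloride across the trisubstituted alkenes, or trigger cation–olefin or phenol–olefin cyclisation involving the ring double bond, while the acetals are cleaved. The fallback sets out from 13 and comes back at 15; it moves the acid step ahead of the formation of the acid-sensitive ring alkene. At the triflate stage the ring double bond is an electron-poor enol triflate that should not protonate, so 3 M HCl/MeOH should give the bis-phenol (3S,4R,5S)-4-(2,6-dihydroxy-3,4-dimethoxybenzoyl)-2-methyl-3-(3-methylbut-2-en-1-yl)-5-phenylcyclohex-1-en-1-yl trifluoromethanesulfonate F4. The reduction of step 9 (Pd(OAc)2, PPh3, Bu3N, HCO2H, DMF) applied to F4 then gives 15 directly.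

**Further compounds**

F1 | step 7 | 2-(methoxymethyl)-1-[(1E,3E)-1-phenylpenta-1,3-dien-3-yl]pyrrolidine (one enantiomer; the structures of F1 and F2 do not show the hand of the auxiliary) | C/C=C(\C=C\c1ccccc1)N1CCCC1COC
F2 | step 7 | [2,6-bis(methoxymethoxy)-3,4-dimethoxyphenyl]{(1S,2S,5R,6R)-4-[2-(methoxymethyl)pyrrolidin-1-yl]-5-methyl-6-(3-methylbut-2-en-1-yl)-2-phenylcyclohex-3-en-1-yl}methanone | COc1cc(OCOC)c(C(=O)[C@H]2[C@H](CC=C(C)C)[C@@H](C)C(N3CCCC3COC)=C[C@@H]2c2ccccc2)c(OCOC)c1OC
F3 | step 8 | [2,6-bis(methoxymethoxy)-3,4-dimethoxyphenyl][(1S,2R,3R,4S,6S)-4-hydroxy-3-methyl-2-(3-methylbut-2-en-1-yl)-6-phenylcyclohexyl]methanone | COc1cc(OCOC)c(C(=O)[C@H]2[C@H](CC=C(C)C)[C@@H](C)[C@@H](O)C[C@@H]2c2ccccc2)c(OCOC)c1OC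
F4 | step 10 | (3S,4R,5S)-4-(2,6-dihydroxy-3,4-dimethoxybenzoyl)-2-methyl-3-(3-methylbut-2-en-1-yl)-5-phenylcyclohex-1-en-1-yl trifluoromethanesulfonate | COc1cc(O)c(C(=O)[C@H]2[C@H](CC=C(C)C)C(C)=C(OS(=O)(=O)C(F)(F)F)C[C@@H]2c2ccccc2)c(O)c1OC
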